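**Retrosynthetic overview** (ring A = fused benzene ring, ring B = the partly saturated carbocycle C1–C4/C4a/C8a, ring C = pendant aryl; 3,4-dihydronaphthalene numbering)
1. Target 10 comes from its tri-O-benzyl ether 9 by one non-reductive global debenzylation; the oxygenation of rings A and C is bought.
2. Ring B of 9 is cut at C1=C2 (the enone, an aldol-condensation retron) and at C4–C4a (aryl–CH2), giving bromoaldehyde 2 (ring A, C1 as CHO, Br on C4a) and the chain C4–C3–C2–C(=O)–ring C.
3. Enabling feature: the only stereocentre, C3, lies β to the ketone carbon and carries two CH2 arms (C2 and C4), so C(=O), C2, C3 and C4 are the four ring carbons of the mirror-symmetric cyclobutanol 6, in which C2 and C4 are enantiotopic. Ligand-controlled β-carbon elimination on palladium opens it, sets C3 and delivers C4 to C4a; the unveiled ketone has one α-CH2 (C2), placed for a six-membered aldol closure onto the ortho-CHO (C1).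
4. 6 comes from aryl Grignard reagent 5 (from bromide 3) and cyclobutanone 4; 2 comes from 1 by O-benzylation.
5. Ring order: rings A and C are bought; the cyclobutane is a bought, temporary ring that is cleaved; ring B is the only ring formed, in the key step.

Key step: step 3

Remark: the sense of enantiotopic bond selection by the chiral P,N ligand cannot be assigned in advance; the ligand antipode that gives (3R) is to be chosen after a first run, both antipodes being accessible.

**Step 1**
Reactants: 1 2-bromo-5-hydroxy-4-methoxybenzaldehyde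
Product: 2 5-(benzyloxy)-2-bromo-4-methoxybenzaldehyde
Conditions: BnBr, K2CO3, DMF, rt
Reagents that add atoms: benzyl bromide, BrCc1ccccc1
Why: The phenoxide formed by K2CO3 undergoes SN2 O-alkylation (Williamson ether synthesis), masking the phenol that would otherwise give an electron-rich phenoxide para to the bromide and retard oxidative addition in step 3.

**Step 2**
Reactants: 3 1-(benzyloxy)-4-bromo-2-methoxybenzene; 4 3-[(benzyloxy)methyl]cyclobutan-1-one
Product: 6 cis-1-[4-(benzyloxy)-3-methoxyphenyl]-3-[(benzyloxy)methyl]cyclobutan-1-ol (OH and CH2OBn on the same face; achiral), via aryl Grignard reagent 5 (not isolated)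
Conditions: Mg, I2 (cat.), THF, 40 °C; then 4, THF, −78 to 0 °C; H2O; chromatography on Et3N-deactivated silica
Reagents that add atoms: none
Why: Grignard formation and 1,2-addition to the strained, electrophilic cyclobutanone should be fast at low temperature, and attack anti to the C3 substituent of the puckered ring should favour the cis carbinol, which has a mirror plane so that only the minor trans isomer has to be removed.

**Step 3**
Reactants: 6 cis-1-[4-(benzyloxy)-3-methoxyphenyl]-3-[(benzyloxy)methyl]cyclobutan-1-ol (1.1 equiv); 2 5-(benzyloxy)-2-bromo-4-methoxybenzaldehyde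
Product: 9 [(3R)-7-(benzyloxy)-3-[(benzyloxy)methyl]-6-methoxy-3,4-dihydronaphthalen-2-yl][4-(benzyloxy)-3-methoxyphenyl]methanone, via keto aldehyde 7 (not isolated), via aldol adduct 8 (not isolated)
Conditions: Pd(OAc)2 (5 mol %), N,N-dimethyl-1-[2-(diphenylphosphino)ferrocenyl]ethylamine (antipode giving 3R, 10 mol %), Cs2CO3 (2.5 equiv), 4 Å MS, toluene, 50 °C, then 90 °C
Reagents that add atoms: none
Why: Proposed new method: zerovalent palladium, formed in situ from Pd(OAc)2 and the phosphine, inserts into the C–Br bond of 2, Cs2CO3 converts the arylpalladium bromide into the arylpalladium alkoxide of 6, strain-driven β-carbon elimination cleaves one of the two enantiotopic ring bonds at the carbinol carbon and C(sp3)–C(sp2) reductive elimination forms the C4–C4a bond of keto aldehyde 7, after which Cs2CO3 enolizes the ketone at C2 and the enolate adds to the ortho-formyl carbon (8) and loses water by E1cB to form C1=C2. The closest known reaction type is the palladium-catalysed enantioselective arylative ring opening of 3-substituted 1-aryl tert-cyclobutanols with aryl bromides under chiral ferrocenyl P,N ligands, here merged in one flask with an ordinary base-mediated intramolecular aldol condensation by placing a formyl group ortho to the bromide. The one ring closed, ring B, forms by a 6-(enolexo)-exo-trig aldol addition. The C3 stereocentre is controlled by the chiral ligand on palladium, which decides which enantiotopic C–C bond migrates; it lies β to the ketone, cannot epimerize by enolization, and the ligand antipode is chosen to give 3R. The step needs reductive elimination to outrun β-hydride elimination of the alkylpalladium intermediate, which the chelating P,N ligand and the ortho-substituted aryl group should favour, and it needs a single aldol outcome, which is secured because the aldehyde is non-enolizable, the ketone has only one α-CH2 (its other flank is ring C) and only the six-membered closure is geometrically available. Because 6 has a mirror plane through the carbinol carbon and C3, enantiotopic bond choice is the only stereochemical issue, and the cis/trans relationship in 6 disappears when the carbinol carbon becomes the ketone.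

**Step 4**
Reactants: 9 [(3R)-7-(benzyloxy)-3-[(benzyloxy)methyl]-6-methoxy-3,4-dihydronaphthalen-2-yl][4-(benzyloxy)-3-methoxyphenyl]methanone
Product: 10 [(3R)-7-hydroxy-3-(hydroxymethyl)-6-methoxy-3,4-dihydronaphthalen-2-yl](4-hydroxy-3-methoxyphenyl)methanone
Conditions: BCl3 (1 M in CH2Cl2, excess), pentamethylbenzene, CH2Cl2, −78 to −20 °C, argon; then H2O
Reagents that add atoms: none
Why: BCl3 coordinates the ether oxygens and cleaves all three O-benzyl bonds while pentamethylbenzene traps the benzyl cations by Friedel–Crafts alkylation, a non-reductive debenzylation that should leave the enone, the styrenyl double bond, the aryl methyl ethers and the non-enolizable C3 stereocentre untouched.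

**Compound list**
1 | 2-bromo-5-hydroxy-4-methoxybenzaldehyde | O=Cc1cc(O)c(OC)cc1Br | starting material
2 | 5-(benzyloxy)-2-bromo-4-methoxybenzaldehyde | O=Cc1cc(OCc2ccccc2)c(OC)cc1Br | intermediate
3 | 1-(benzyloxy)-4-bromo-2-methoxybenzene | COc1cc(Br)ccc1OCc1ccccc1 | starting material
4 | 3-[(benzyloxy)methyl]cyclobutan-1-one | O=C1CC(COCc2ccccc2)C1 | starting material
5 | [4-(benzyloxy)-3-methoxyphenyl]magnesium bromide | COc1cc([Mg]Br)ccc1OCc1ccccc1 | intermediate
6 | cis-1-[4-(benzyloxy)-3-methoxyphenyl]-3-[(benzyloxy)methyl]cyclobutan-1-ol | O[C@]1(c2ccc(OCc3ccccc3)c(OC)c2)C[C@H](COCc2ccccc2)C1 | intermediate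
7 | 5-(benzyloxy)-2-{(2R)-4-[4-(benzyloxy)-3-methoxyphenyl]-2-[(benzyloxy)methyl]-4-oxobutyl}-4-methoxybenzaldehyde | COc1cc(C(=O)C[C@H](COCc2ccccc2)Cc2cc(OC)c(OCc3ccccc3)cc2C=O)ccc1OCc1ccccc1 | intermediate
8 | [(3R)-7-(benzyloxy)-3-[(benzyloxy)methyl]-1-hydroxy-6-methoxy-1,2,3,4-tetrahydronaphthalen-2-yl][4-(benzyloxy)-3-methoxyphenyl]methanone (C1/C2 diastereomers) | COc1cc(C(=O)C2C(O)c3cc(OCc4ccccc4)c(OC)cc3C[C@H]2COCc2ccccc2)ccc1OCc1ccccc1 | intermediate
9 | [(3R)-7-(benzyloxy)-3-[(benzyloxy)methyl]-6-methoxy-3,4-dihydronaphthalen-2-yl][4-(benzyloxy)-3-methoxyphenyl]methanone | COc1cc(C(=O)C2=Cc3cc(OCc4ccccc4)c(OC)cc3C[C@H]2COCc2ccccc2)ccc1OCc1ccccc1 | intermediate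
10 | [(3R)-7-hydroxy-3-(hydroxymethyl)-6-methoxy-3,4-dihydronaphthalen-2-yl](4-hydroxy-3-methoxyphenyl)methanone | COc1cc(C(=O)C2=Cc3cc(O)c(OC)cc3C[C@H]2CO)ccc1O | target

**Total step count:** 4. **Longest linear sequence:** 3 steps (3 and 4 to 6, then 9, then 10; equally 1 to 2, then 9, then 10).

**Steps most likely to fail**

Step 3 (Proposed new method). The free ortho-formyl group may act out of sequence: hemiacetal formation with the palladium alkoxide, intermolecular aldol reaction or palladium-catalysed α-arylation of 7 with unconsumed 2, alongside β-hydride elimination of the alkylpalladium intermediate, so that the cascade stalls or gives ring-opened by-products. The fallback uses known chemistry only, sets out from 2 (6 unchanged) and comes back to the route at 7. The aldehyde of 2 is masked with ethane-1,2-diol (p-TsOH, toluene, Dean–Stark) as 2-[5-(benzyloxy)-2-bromo-4-methoxyphenyl]-1,3-dioxolane F1. F1 and 6 are then joined by the established enantioselective palladium-catalysed arylative ring opening of tert-cyclobutanols (Pd(OAc)2, the same P,N ligand, Cs2CO3, toluene, 50 °C), now with an aryl bromide that carries no reactive carbonyl group, to give (3R)-1-[4-(benzyloxy)-3-methoxyphenyl]-3-[(benzyloxy)methyl]-4-[4-(benzyloxy)-2-(1,3-dioxolan-2-yl)-5-methoxyphenyl]butan-1-one F2. Aqueous HCl in THF should unmask the aldehyde to give 7, isolated in this variant, and piperidinium acetate in toluene at 80 °C should close 7 through 8 to 9 by a conventional intramolecular aldol condensation.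

Step 4. Cleavage of the primary alkyl benzyl ether may lag behind that of the two aryl benzyl ethers, forcing temperatures at which BCl3 begins to demethylate the guaiacol units or to add chloride or benzyl cations to the electron-rich styrenyl enone. The fallback replaces Lewis-acid-labile by fluoride-labile protection before the enone exists; it sets out from 6 and 1 and comes back at 10. Hydrogenolysis of 6 (H2, 10% Pd/C, EtOAc, rt, neutral) should give cis-1-(4-hydroxy-3-methoxyphenyl)-3-(hydroxymethyl)cyclobutan-1-ol F3. Silylation of the phenol and the primary alcohol only (TIPSCl, imidazole, DMF) should give cis-1-{3-methoxy-4-[(triisopropylsilyl)oxy]phenyl}-3-{[(triisopropylsilyl)oxy]methyl}cyclobutan-1-ol F4. Silylation of 1 under the same conditions should give 2-bromo-4-methoxy-5-[(triisopropylsilyl)oxy]benzaldehyde F5. The conditions of step 3 applied to F4 and F5 should pass through the tris(triisopropylsilyl) keto aldehyde F6 and the tris(triisopropylsilyl) aldol adduct F7 to the tris(triisopropylsilyl) dihydronaphthalenyl ketone F8. Tetrabutylammonium fluoride buffered with AcOH (THF, 0 °C) should then release 10.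

Step 2. Facial selectivity in the addition may be modest, leaving a cis/trans mixture of oily, acid-sensitive tertiary benzylic cyclobutanols that resists separation and partly ionizes on silica. The fallback builds the carbinol on an ester-bearing ring, where the diastereomers should be easier to separate by crystallization or chromatography; it sets out from 3 (through 5) and comes back at 6. Grignard reagent 5 is added at −78 °C in THF to commercial ethyl 3-oxocyclobutane-1-carboxylate (CCOC(=O)C1CC(=O)C1), ketone-selectively, to give ethyl cis-3-[4-(benzyloxy)-3-methoxyphenyl]-3-hydroxycyclobutane-1-carboxylate F9, which is purified at this stage. LiAlH4 (THF, 0 °C) should reduce it to cis-1-[4-(benzyloxy)-3-methoxyphenyl]-3-(hydroxymethyl)cyclobutan-1-ol F10, and selective O-benzylation of the primary alcohol (NaH, 1 equiv, BnBr, Bu4NI, THF, 0 °C) should give 6.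

**Further compounds**
F1 | step 3 | 2-[5-(benzyloxy)-2-bromo-4-methoxyphenyl]-1,3-dioxolane | COc1cc(Br)c(C2OCCO2)cc1OCc1ccccc1
F2 | step 3 | (3R)-1-[4-(benzyloxy)-3-methoxyphenyl]-3-[(benzyloxy)methyl]-4-[4-(benzyloxy)-2-(1,3-dioxolan-2-yl)-5-methoxyphenyl]butan-1-one | COc1cc(C(=O)C[C@H](COCc2ccccc2)Cc2cc(OC)c(OCc3ccccc3)cc2C4OCCO4)ccc1OCc1ccccc1
F3 | step 4 | cis-1-(4-hydroxy-3-methoxyphenyl)-3-(hydroxymethyl)cyclobutan-1-ol | O[C@]1(c2ccc(O)c(OC)c2)C[C@H](CO)C1
F4 | step 4 | cis-1-{3-methoxy-4-[(triisopropylsilyl)oxy]phenyl}-3-{[(triisopropylsilyl)oxy]methyl}cyclobutan-1-ol | O[C@]1(c2ccc(O[Si](C(C)C)(C(C)C)C(C)C)c(OC)c2)C[C@H](CO[Si](C(C)C)(C(C)C)C(C)C)C1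
F5 | step 4 | 2-bromo-4-methoxy-5-[(triisopropylsilyl)oxy]benzaldehyde | O=Cc1cc(O[Si](C(C)C)(C(C)C)C(C)C)c(OC)cc1Br
F6 | step 4 | 4-methoxy-2-{(2R)-4-{3-methoxy-4-[(triisopropylsilyl)oxy]phenyl}-4-oxo-2-{[(triisopropylsilyl)oxy]methyl}butyl}-5-[(triisopropylsilyl)oxy]benzaldehyde | COc1cc(C(=O)C[C@H](CO[Si](C(C)C)(C(C)C)C(C)C)Cc2cc(OC)c(O[Si](C(C)C)(C(C)C)C(C)C)cc2C=O)ccc1O[Si](C(C)C)(C(C)C)C(C)C
F7 | step 4 | {(3R)-1-hydroxy-6-methoxy-7-[(triisopropylsilyl)oxy]-3-{[(triisopropylsilyl)oxy]methyl}-1,2,3,4-tetrahydronaphthalen-2-yl}{3-methoxy-4-[(triisopropylsilyl)oxy]phenyl}methanone | COc1cc(C(=O)C2C(O)c3cc(O[Si](C(C)C)(C(C)C)C(C)C)c(OC)cc3C[C@H]2CO[Si](C(C)C)(C(C)C)C(C)C)ccc1O[Si](C(C)C)(C(C)C)C(C)C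
F8 | step 4 | {(3R)-6-methoxy-7-[(triisopropylsilyl)oxy]-3-{[(triisopropylsilyl)oxy]methyl}-3,4-dihydronaphthalen-2-yl}{3-methoxy-4-[(triisopropylsilyl)oxy]phenyl}methanone | COc1cc(C(=O)C2=Cc3cc(O[Si](C(C)C)(C(C)C)C(C)C)c(OC)cc3C[C@H]2CO[Si](C(C)C)(C(C)C)C(C)C)ccc1O[Si](C(C)C)(C(C)C)C(C)C
F9 | step 2 | ethyl cis-3-[4-(benzyloxy)-3-methoxyphenyl]-3-hydroxycyclobutane-1-carboxylate | O[C@]1(c2ccc(OCc3ccccc3)c(OC)c2)C[C@H](C(=O)OCC)C1
F10 | step 2 | cis-1-[4-(benzyloxy)-3-methoxyphenyl]-3-(hydroxymethyl)cyclobutan-1-ol | O[C@]1(c2ccc(OCc3ccccc3)c(OC)c2)C[C@H](CO)C1
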